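The runs were computed for an exercise; the scatter is artificial.

Which set-up gives the highest share of E among what became E or G: blue, red, violet or grey?

common to all: L 1.4 mol%
- epsilon: X 0.20 M; Q 0.20 M; J 2.2 equiv; run made earlier
- alpha: X 0.13 M; Q 0.13 M; J 2.2 equiv; run made earlier
- gamma: X 0.30 M; Q 0.30 M; J 2.2 equiv; run made earlier
- blue: X 0.20 M; Q 0.20 M; J 2.20 equiv; plug flow through a tube for 8.0 h, no back-mixing; time 8.0 h
- red: X 0.20 M; Q 0.20 M; J 2.20 equiv (fed, over 4.00 h); all but J at the start; J goes in evenly over 4.00 h, the run ends at 8.0 h; time 8.0 h
- violet: X 0.20 M; Q 0.20 M; J 2.20 equiv; a closed flask charged with all of it at once and left for 8.0 h; time 8.0 h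
- grey: X 0.20 M; Q 0.20 M; J 2.20 equiv; a single well-mixed tank run continuously and read at steady state, 8.0 h in it on average

| run | time / h | E / % | G / % |
|---|---|---|---|
| epsilon | 0.417 | 32 | 2 |
| epsilon | 1.33 | 55 | 6 |
| epsilon | 2.50 | 70 | 6 |
| epsilon | 3.00 | 75 | 5 |
| epsilon | 5.00 | 81 | 10 |
| epsilon | 6.00 | 83 | 6 |
| epsilon | 8.00 | 85 | 10 |
| alpha | 1.33 | 40 | 3 |
| alpha | 3.00 | 59 | 3 |
| alpha | 4.00 | 64 | 6 |
| alpha | 6.00 | 72 | 4 |
| alpha | 8.00 | 75 | 9 |
| alpha | 10.0 | 81 | 9 |
| gamma | 0.833 | 61 | 6 |
| gamma | 1.33 | 70 | 9 |
| gamma | 2.00 | 78 | 9 |
| gamma | 2.50 | 81 | 9 |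
| gamma | 4.00 | 82 | 12 |
| gamma | 6.00 | 85 | 7 |
| gamma | 10.0 | 87 | 12 |

(scatter of a reading: 1.5 percentage points)

1. the set-up with the highest share of E in all that became E or G, at the outlet or at the end ("none" if the first two lie within 2 percentage points) (blue / red / violet / grey / none)
2. share of E in all that became E or G, at the outlet or at the end, blue
3. share of E in all that became E or G, at the outlet or at the end, red
4. share of E in all that became E or G, at the outlet or at the end, violet
5. share of E in all that became E or G, at the outlet or at the end, grey

- L is single-handed; X and Q are mirror images of each other, charged as a racemate, each of them at the stated concentration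
- the stated concentrations are those of everything mixed, before any reaction; amounts are the same in each set-up
- the feed brings no volume worth counting
- the earlier runs were made in a closed, stirred flask

I follow one substrate molecule to its fork, and I read the ladder of times from the epsilon run, which is violet's recipe in the same kind of closed flask. The burst stands on the fastest rung: E reaches 32% at 0.417 h. Counted against the X charged, that reads as a half-life of X, τb, of 0.283 h. On the next rung, E stands at 75% at 3.00 h, more than the X charged, so Q is turning into X. On the slowest rung, what is neither E nor G falls from 20.0% at 3.00 h to 5.00% at 8.00 h. That reads as a tail half-life, τt, of 2.50 h, ten times τb.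

On that tail I take X and Q as level, and I suppose that both branches of the fork use J and L alike, so a vessel changes when J arrives but not the odds. The E and G readings pooled from 5.00 h onward give 90.5%. This is my fork share f, the cumulative chance, burst included, that a reacting substrate molecule leaves as E. I therefore expect blue, red, violet and grey near f, with no winner.

The forecast also says none. It gives blue 91.5% and violet 91.5%, each from 89.5% to 93%, and grey 92%, from 89% to 95%. Unlike me, it puts red lower, at 89%, from 85% to 94%: “Slow J feed forfeits the free burst, keeps Q exposed longer and ends less complete”.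

The flask gives none: blue 90.9%, red 91.7%, violet 90.9%, grey 91.5%.

    X ⇌ Q (k = 6.50 × 10⁻⁴ s⁻¹)
    J + L + X → L + E (k = 0.690 M⁻² s⁻¹)
    J + L + Q → L + G (k = 0.0560 M⁻² s⁻¹)
    J ⇌ D (K = 0.240, k = 8.70 × 10⁻⁴ s⁻¹)

Red and grey stand 0.20 percentage points apart, inside the margin of 2 points, and f lies 0.40 points below violet. A neighbour of red, charged with 0.550 equiv of J, a quarter of the recipe, gives 92.3%, 1.8 points above f. At its end it holds E at 25.2% and Q at 36.4%.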